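With the tetralone numbered C1 (carbonyl) to C4, C4a and C8a, and the naphthalene N1–N8, the sole stereocentre C4 is a diarylmethine. It is bonded to ring A (the hydroquinone ring, via C4a), to N1 and to the C3–C2 chain. The route exploits this. A ring A styrene (C4=C3) takes up a benzyl acetate radical (C2) at C3 and the naphthyl group at C4 in one copper/bis(oxazoline) radical relay, creating C2–C3, C4–N1 and (R)-C4 together. The precursor, a 3,6-bis(benzyloxy)-2-vinylbenzoate, already carries the C1 carboxyl on C8a, so ring C closes by Dieckmann condensation. Every ester and protecting group is benzyl, so one neutral hydrogenolysis deprotects and decarboxylates.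

Key step: step 7

Assumption: the sense of induction of the bis(oxazoline) cannot be predicted with confidence for this congested pair. The ligand antipode that delivers (R)-13 is to be fixed in a pilot run; both antipodes are commercial.

Step 1
Reactants: 1 2-bromobenzene-1,4-diol (bromohydroquinone)
Product: 2 1,4-bis(benzyloxy)-2-bromobenzene
Conditions: BnBr (2.2 equiv), K2CO3, DMF, 50 °C, argon
Reagents that add atoms: benzyl bromide, BrCc1ccccc1
Why: Double Williamson etherification of a hydroquinone with a reactive benzylic halide under carbonate base is routine, and exclusion of air prevents oxidation to the quinone.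

Step 2
Reactants: 2 1,4-bis(benzyloxy)-2-bromobenzene
Product: 4 benzyl 3,6-bis(benzyloxy)-2-bromobenzoate, via the 2-bromoaryllithium 3 (not isolated)
Conditions: LDA (1.1 equiv), THF, −78 °C; cannulated into ClCO2Bn (2 equiv), THF, −78 °C
Reagents that add atoms: benzyl chloroformate, O=C(Cl)OCc1ccccc1
Why: Directed ortho-metalation: the ring C–H flanked by bromine and a benzyloxy group is the most acidic site, LDA at −78 °C removes it below the temperature at which LiBr is lost to the aryne and without touching the benzylic ether positions, and inverse quenching with the chloroformate installs the future C1 carboxyl next to the bromide, a contiguous pattern that electrophilic halogenation of a 2,5-dialkoxybenzoate (expected at the open position para to the ester) would not deliver.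

Step 3
Reactants: 4 benzyl 3,6-bis(benzyloxy)-2-bromobenzoate
Product: 5 benzyl 3,6-bis(benzyloxy)-2-vinylbenzoate
Conditions: vinylboronic acid pinacol ester (1.5 equiv), Pd(OAc)2 (3 mol %), SPhos (6 mol %), K3PO4, toluene/H2O, 90 °C
Reagents that add atoms: vinylboronic acid pinacol ester, C=CB1OC(C)(C)C(C)(C)O1
Why: Suzuki–Miyaura coupling: the bulky electron-rich biarylphosphine lets zerovalent palladium insert into the doubly ortho-substituted C–Br bond, vinyl transfer is fast, and the hindered benzyl ester is inert to aqueous phosphate.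

Step 4
Reactants: 6 5-methoxynaphthalen-1-ol (5-methoxy-1-naphthol)
Product: 7 4-bromo-5-methoxynaphthalen-1-ol
Conditions: NBS (1.0 equiv), MeCN, −20 → 0 °C, dark
Reagents that add atoms: N-bromosuccinimide, O=C1CCC(=O)N1Br
Why: Electrophilic aromatic bromination: the free naphthol is the strongest donor and NBS in acetonitrile favours its para α-position C4 over C2, whereas bromination after O-benzylation would face two nearly equivalent para sites on the two rings.

Step 5
Reactants: 7 4-bromo-5-methoxynaphthalen-1-ol
Product: 8 1-(benzyloxy)-4-bromo-5-methoxynaphthalene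
Conditions: BnBr (1.1 equiv), K2CO3, DMF, rt
Reagents that add atoms: benzyl bromide, BrCc1ccccc1
Why: Williamson etherification of the only acidic OH, carried out promptly because bromonaphthols oxidise easily.

Step 6
Reactants: 8 1-(benzyloxy)-4-bromo-5-methoxynaphthalene
Product: 11 [4-(benzyloxy)-8-methoxynaphthalen-1-yl]boronic acid, via the naphthyllithium 9 (not isolated), via the lithium triisopropoxyborate 10 (not isolated)
Conditions: n-BuLi (1.05 equiv), THF, −78 °C; B(OiPr)3, −78 °C → rt; 1 M HCl, 0 °C, brief
Reagents that add atoms: triisopropyl borate, CC(C)OB(OC(C)C)OC(C)C; water, O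
Why: Bromine–lithium exchange, faster at −78 °C than benzylic deprotonation and assisted by the peri methoxy group, followed by borate trapping and short hydrolysis is the standard entry to hindered arylboronic acids.

Step 7
Reactants: 5 benzyl 3,6-bis(benzyloxy)-2-vinylbenzoate; 11 [4-(benzyloxy)-8-methoxynaphthalen-1-yl]boronic acid; 12 benzyl bromoacetate
Product: 13 benzyl 3,6-bis(benzyloxy)-2-{(1R)-4-(benzyloxy)-1-[4-(benzyloxy)-8-methoxynaphthalen-1-yl]-4-oxobutyl}benzoate
Conditions: Cu(MeCN)4PF6 (10 mol %), Ph-BOX [2,2'-(propane-2,2-diyl)bis(4-phenyl-4,5-dihydrooxazole), (S,S) or (R,R) as fixed by the pilot run] (12 mol %), 11 (2 equiv) premixed with LiOtBu (2 equiv), 12 (2 equiv, syringe pump), CH2Cl2/DMF, 0 °C → rt, argon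
Reagents that add atoms: none
Why: Ligated monovalent copper (as its tert-butoxide or aryl complex) abstracts bromine from 12 and the resulting electrophilic benzyloxycarbonylmethyl radical adds to the unsubstituted terminus C3 of 5 (C2–C3), while transmetalation from the lithium boronate of 11 furnishes the chiral aryl–copper partner that captures the C4 benzylic radical; reductive elimination from the trivalent copper intermediate forms C4–N1 and regenerates monovalent copper. The closest known reaction type is the copper/bis(oxazoline)-catalysed enantioselective three-component 1,2-alkylarylation (radical-relay carboarylation) of vinylarenes with alkyl bromides and arylboronic acids. No ring is closed; the step makes two skeletal bonds and the only stereocentre. C4 is set under catalyst control, the ligand pocket deciding which face of the prochiral radical is bound and eliminated, so the choice of ligand antipode fixes (R). Regioselectivity rests on formation of the benzylic rather than a primary radical and on polarity matching of the electrophilic radical with the dialkoxy-substituted styrene, and the α-bromo ester is the only halide that monovalent copper can activate. Arylation has to outrun bromine transfer, oxidation to the cation with lactonisation onto the neighbouring ester, and dimerisation, which excess boronate and slow addition of 12 should favour, although the two ortho groups of ring A and the peri methoxy group on N8 make this capture the one demanding event of the route.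

Step 8
Reactants: 13 benzyl 3,6-bis(benzyloxy)-2-{(1R)-4-(benzyloxy)-1-[4-(benzyloxy)-8-methoxynaphthalen-1-yl]-4-oxobutyl}benzoate
Product: 14 benzyl (4R)-5,8-bis(benzyloxy)-4-[4-(benzyloxy)-8-methoxynaphthalen-1-yl]-1-oxo-1,2,3,4-tetrahydronaphthalene-2-carboxylate (C2 epimers and enol form, inconsequential)
Conditions: LiHMDS (2.5 equiv), THF, −78 °C → rt; 1 M HCl
Reagents that add atoms: none
Why: Dieckmann condensation: only the butanoate has α-hydrogens, six-membered closure is helped by the bulky C4 substituents and driven by deprotonation of the β-keto ester, the expelled benzyloxide can only cause degenerate ester exchange, and the silylamide is far too weak to remove the C4–H, so the stereocentre is untouched.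

Step 9
Reactants: 14 benzyl (4R)-5,8-bis(benzyloxy)-4-[4-(benzyloxy)-8-methoxynaphthalen-1-yl]-1-oxo-1,2,3,4-tetrahydronaphthalene-2-carboxylate
Product: 16 (4R)-5,8-dihydroxy-4-(4-hydroxy-8-methoxynaphthalen-1-yl)-3,4-dihydronaphthalen-1(2H)-one, via the β-keto acid 15 (not isolated)
Conditions: H2 (1 atm), 10% Pd/C, EtOAc/EtOH, rt; filtered under argon, then 45 °C
Reagents that add atoms: none
Why: Catalytic hydrogenolysis of the three aryl benzyl ethers and the benzyl ester under neutral conditions, followed by spontaneous decarboxylation of the β-keto acid, should leave the hydrogen-bonded aryl ketone, the methyl ether and the non-acidic C4 centre unchanged.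

Compound list
1 | 2-bromobenzene-1,4-diol | Oc1ccc(O)c(Br)c1 | starting material
2 | 1,4-bis(benzyloxy)-2-bromobenzene | Brc1cc(OCc2ccccc2)ccc1OCc1ccccc1 | intermediate
3 | [3,6-bis(benzyloxy)-2-bromophenyl]lithium | [Li]c1c(Br)c(OCc2ccccc2)ccc1OCc1ccccc1 | intermediate
4 | benzyl 3,6-bis(benzyloxy)-2-bromobenzoate | O=C(OCc1ccccc1)c1c(Br)c(OCc2ccccc2)ccc1OCc1ccccc1 | intermediate
5 | benzyl 3,6-bis(benzyloxy)-2-vinylbenzoate | C=Cc1c(OCc2ccccc2)ccc(OCc2ccccc2)c1C(=O)OCc1ccccc1 | intermediate
6 | 5-methoxynaphthalen-1-ol | COc1cccc2c(O)cccc12 | starting material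
7 | 4-bromo-5-methoxynaphthalen-1-ol | COc1cccc2c(O)ccc(Br)c12 | intermediate
8 | 1-(benzyloxy)-4-bromo-5-methoxynaphthalene | COc1cccc2c(OCc3ccccc3)ccc(Br)c12 | intermediate
9 | [4-(benzyloxy)-8-methoxynaphthalen-1-yl]lithium | COc1cccc2c(OCc3ccccc3)ccc([Li])c12 | intermediate
10 | lithium [4-(benzyloxy)-8-methoxynaphthalen-1-yl]tri(propan-2-yloxy)borate | [Li+].COc1cccc2c(OCc3ccccc3)ccc([B-](OC(C)C)(OC(C)C)OC(C)C)c12 | intermediate
11 | [4-(benzyloxy)-8-methoxynaphthalen-1-yl]boronic acid | COc1cccc2c(OCc3ccccc3)ccc(B(O)O)c12 | intermediate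
12 | benzyl bromoacetate | O=C(CBr)OCc1ccccc1 | starting material
13 | benzyl 3,6-bis(benzyloxy)-2-{(1R)-4-(benzyloxy)-1-[4-(benzyloxy)-8-methoxynaphthalen-1-yl]-4-oxobutyl}benzoate | COc1cccc2c(OCc3ccccc3)ccc([C@@H](CCC(=O)OCc3ccccc3)c3c(OCc4ccccc4)ccc(OCc4ccccc4)c3C(=O)OCc3ccccc3)c12 | intermediate
14 | benzyl (4R)-5,8-bis(benzyloxy)-4-[4-(benzyloxy)-8-methoxynaphthalen-1-yl]-1-oxo-1,2,3,4-tetrahydronaphthalene-2-carboxylate (C2 undefined) | COc1cccc2c(OCc3ccccc3)ccc([C@H]3CC(C(=O)OCc4ccccc4)C(=O)c4c(OCc5ccccc5)ccc(OCc5ccccc5)c43)c12 | intermediate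
15 | (4R)-5,8-dihydroxy-4-(4-hydroxy-8-methoxynaphthalen-1-yl)-1-oxo-1,2,3,4-tetrahydronaphthalene-2-carboxylic acid (C2 undefined) | COc1cccc2c(O)ccc([C@H]3CC(C(=O)O)C(=O)c4c(O)ccc(O)c43)c12 | intermediate
16 | (4R)-5,8-dihydroxy-4-(4-hydroxy-8-methoxynaphthalen-1-yl)-3,4-dihydronaphthalen-1(2H)-one | COc1cccc2c(O)ccc([C@H]3CCC(=O)c4c(O)ccc(O)c43)c12 | target

Total step count: 9. Longest linear sequence: 6 (steps 1–3 or steps 4–6, then steps 7–9).

Steps most likely to fail

1. Step 7. Several things could go wrong:
   - Transmetalation of the peri-substituted boronic acid may be slow and lose out to protodeboronation.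
   - Capture of the twisted, doubly ortho-flanked benzylic radical may lag behind bromine transfer, lactonisation onto the neighbouring ester or dimerisation.
   - Facial selectivity may be poor.

   The fallback removes the C8a carboxyl and closes ring C electrophilically. It sets out from 2 and comes back at 16. Vinylation of 2 under the conditions of step 3 would give 1,4-bis(benzyloxy)-2-vinylbenzene F1, a styrene with one ortho group and no neighbouring ester. The copper-catalysed coupling with 11 and 12, now on an ordinary vinylarene, would give benzyl (4R)-4-[2,5-bis(benzyloxy)phenyl]-4-[4-(benzyloxy)-8-methoxynaphthalen-1-yl]butanoate F2. LiOH in THF/H2O would give (4R)-4-[2,5-bis(benzyloxy)phenyl]-4-[4-(benzyloxy)-8-methoxynaphthalen-1-yl]butanoic acid F3. Intramolecular Friedel–Crafts acylation (TFAA, CH2Cl2, 0 °C) should then occur at C8a–H, which is ortho to the C8 benzyloxy group, whereas the rival position N2 is meta to its donor. This would give (4R)-5,8-bis(benzyloxy)-4-[4-(benzyloxy)-8-methoxynaphthalen-1-yl]-3,4-dihydronaphthalen-1(2H)-one F4. Hydrogenolysis as in step 9 leads to 16.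

2. Step 8. The enolate may fail to reach the carbonyl of a benzoate flanked on both sides, or the adduct may revert before it is deprotonated. The fallback replaces the ester acceptor by a linear, unhindered nitrile. It sets out from 2 and comes back at 14. Lithiation of 2 as in step 2 (via 3) and quenching with 4-toluenesulfonyl cyanide would give 3,6-bis(benzyloxy)-2-bromobenzonitrile F5. Vinylation as in step 3 would give 3,6-bis(benzyloxy)-2-vinylbenzonitrile F6. The coupling of step 7 with 11 and 12 would give benzyl (4R)-4-[3,6-bis(benzyloxy)-2-cyanophenyl]-4-[4-(benzyloxy)-8-methoxynaphthalen-1-yl]butanoate F7. Thorpe–Ziegler-type cyclisation (LiHMDS, THF) would give benzyl (4R)-1-amino-5,8-bis(benzyloxy)-4-[4-(benzyloxy)-8-methoxynaphthalen-1-yl]-3,4-dihydronaphthalene-2-carboxylate F8. Mild hydrolysis of this enamino ester (1 M HCl, THF) gives 14.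

3. Step 2. Loss of LiBr from the lithiated bromoarene (aryne formation), metalation at a benzylic position, or consumption of the chloroformate by the liberated amine may erode the step. The fallback avoids a halogen next to the metalated carbon. It sets out from 2 and comes back at 5. Bromine–lithium exchange on 2 (n-BuLi, THF, −78 °C) and quenching with benzyl chloroformate would give benzyl 2,5-bis(benzyloxy)benzoate F9. Ester-directed magnesiation with TMPMgCl·LiCl at the C–H flanked by the ester and a benzyloxy group, then iodine, would give benzyl 3,6-bis(benzyloxy)-2-iodobenzoate F10. Vinylation as in step 3 gives 5.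

Further compounds
F1 | step 7 | 1,4-bis(benzyloxy)-2-vinylbenzene | C=Cc1cc(OCc2ccccc2)ccc1OCc1ccccc1
F2 | step 7 | benzyl (4R)-4-[2,5-bis(benzyloxy)phenyl]-4-[4-(benzyloxy)-8-methoxynaphthalen-1-yl]butanoate | COc1cccc2c(OCc3ccccc3)ccc([C@@H](CCC(=O)OCc3ccccc3)c3cc(OCc4ccccc4)ccc3OCc3ccccc3)c12
F3 | step 7 | (4R)-4-[2,5-bis(benzyloxy)phenyl]-4-[4-(benzyloxy)-8-methoxynaphthalen-1-yl]butanoic acid | COc1cccc2c(OCc3ccccc3)ccc([C@@H](CCC(=O)O)c3cc(OCc4ccccc4)ccc3OCc3ccccc3)c12
F4 | step 7 | (4R)-5,8-bis(benzyloxy)-4-[4-(benzyloxy)-8-methoxynaphthalen-1-yl]-3,4-dihydronaphthalen-1(2H)-one | COc1cccc2c(OCc3ccccc3)ccc([C@H]3CCC(=O)c4c(OCc5ccccc5)ccc(OCc5ccccc5)c43)c12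
F5 | step 8 | 3,6-bis(benzyloxy)-2-bromobenzonitrile | N#Cc1c(Br)c(OCc2ccccc2)ccc1OCc1ccccc1
F6 | step 8 | 3,6-bis(benzyloxy)-2-vinylbenzonitrile | C=Cc1c(OCc2ccccc2)ccc(OCc2ccccc2)c1C#N
F7 | step 8 | benzyl (4R)-4-[3,6-bis(benzyloxy)-2-cyanophenyl]-4-[4-(benzyloxy)-8-methoxynaphthalen-1-yl]butanoate | COc1cccc2c(OCc3ccccc3)ccc([C@@H](CCC(=O)OCc3ccccc3)c3c(OCc4ccccc4)ccc(OCc4ccccc4)c3C#N)c12
F8 | step 8 | benzyl (4R)-1-amino-5,8-bis(benzyloxy)-4-[4-(benzyloxy)-8-methoxynaphthalen-1-yl]-3,4-dihydronaphthalene-2-carboxylate | COc1cccc2c(OCc3ccccc3)ccc([C@H]3CC(C(=O)OCc4ccccc4)=C(N)c4c(OCc5ccccc5)ccc(OCc5ccccc5)c43)c12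
F9 | step 2 | benzyl 2,5-bis(benzyloxy)benzoate | O=C(OCc1ccccc1)c1cc(OCc2ccccc2)ccc1OCc1ccccc1
F10 | step 2 | benzyl 3,6-bis(benzyloxy)-2-iodobenzoate | O=C(OCc1ccccc1)c1c(I)c(OCc2ccccc2)ccc1OCc1ccccc1
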